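**Retrosynthetic overview**

1. Benzofuran numbering is used (O1, C2, C3, C3a, C4–C7, C7a; ring A = carbocycle, ring B = dihydrofuran). The C5 gem-diprenyl / C4 ketone array of target 18 is the Claisen product of the aryl 1,1-dimethylallyl ether 17, and the C2 carbinol of 17 is the double methyl adduct of ester 15.
2. The strategy rests on ring B: its stereocentre C2 is bonded to both the benzylic C3H2 and O1, which sit on the adjacent ring-A carbons C3a and C7a. Ring B is therefore an ortho-quinone methide (C3=C3a–C7a=O1) plus one carbon.
3. Ester 15 is disconnected to quinone methide 13 and the ester-stabilised sulfonium ylide 12 in a [4+1] annulation (bond C3–C2, then bond O1–C2). 13 is released from ammonium salt 10, made from Mannich base 9; the C4 ether fixes the fusion sense and is the latent second prenyl group.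
4. 9 comes from phloroglucinol 1 by C-acylation, mono-C-prenylation, para-O-propargylation, Mannich aminomethylation and semihydrogenation.
5. Ring order: ring A is present from the start as the arene, ring B is closed in step 8, and ring A is dearomatised in the last step.

Key step: step 8

Assumption: the sense of induction of the squaramide in step 8 cannot be assigned in advance; of the quinine- and quinidine-derived pseudo-enantiomers, the catalyst chosen is the one that delivers (2R)-15.

**Route**

Step 1
Reactants: 1 phloroglucinol; 2 isovaleryl chloride (3-methylbutanoyl chloride)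
Product: 3 3-methyl-1-(2,4,6-trihydroxyphenyl)butan-1-one
Conditions: AlCl3, PhNO2, 65 °C; then cold aq HCl
Reagents that add atoms: none
Why: Friedel–Crafts C-acylation of the symmetric, strongly activated triphenol should stop at the monoketone because the acyl group deactivates the ring towards a second acylation.

Step 2
Reactants: 3 3-methyl-1-(2,4,6-trihydroxyphenyl)butan-1-one; 4 prenyl bromide (1-bromo-3-methylbut-2-ene)
Product: 5 3-methyl-1-[2,4,6-trihydroxy-3-(3-methylbut-2-enyl)phenyl]butan-1-one
Conditions: 4 (0.9 equiv), 10% aq KOH, 0 °C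
Reagents that add atoms: none
Why: C-alkylation of the ambident acylphloroglucinolate in water (solvated oxygens favour attack through carbon) with a slight deficit of the bromide should give the mono-C-prenyl compound, separable from recovered 3 and the diprenyl by-product.

Step 3
Reactants: 5 3-methyl-1-[2,4,6-trihydroxy-3-(3-methylbut-2-enyl)phenyl]butan-1-one; 6 3-chloro-3-methylbut-1-yne
Product: 7 1-[2,6-dihydroxy-4-(2-methylbut-3-yn-2-yloxy)-3-(3-methylbut-2-enyl)phenyl]-3-methylbutan-1-one
Conditions: CuCl2·2H2O (1 mol%), DBU (1.3 equiv), MeCN, 0 °C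
Reagents that add atoms: none
Why: copper-catalysed propargylic etherification of a phenol by a tertiary propargylic chloride should take place at the hydroxyl para to the acyl group, which is the most acidic one and, unlike the two ortho hydroxyls, is neither chelated to nor shielded by the ketone.

Step 4
Reactants: 7 1-[2,6-dihydroxy-4-(2-methylbut-3-yn-2-yloxy)-3-(3-methylbut-2-enyl)phenyl]-3-methylbutan-1-one
Product: 8 1-[3-[(dimethylamino)methyl]-2,6-dihydroxy-4-(2-methylbut-3-yn-2-yloxy)-5-(3-methylbut-2-enyl)phenyl]-3-methylbutan-1-one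
Conditions: CH2O (37% aq), Me2NH (40% aq), EtOH, 0 °C to rt
Reagents that add atoms: formaldehyde, C=O; dimethylamine, CNC
Why: phenolic Mannich reaction at the only unsubstituted ring carbon, which is ortho and para to hydroxyl groups; it is placed before the alkyne reduction so that an allyl aryl ether with a free ortho position, prone to an ordinary aromatic Claisen shift, never exists.

Step 5
Reactants: 8 1-[3-[(dimethylamino)methyl]-2,6-dihydroxy-4-(2-methylbut-3-yn-2-yloxy)-5-(3-methylbut-2-enyl)phenyl]-3-methylbutan-1-one
Product: 9 1-[3-[(dimethylamino)methyl]-2,6-dihydroxy-4-(2-methylbut-3-en-2-yloxy)-5-(3-methylbut-2-enyl)phenyl]-3-methylbutan-1-one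
Conditions: H2 (1 atm), Pd/CaCO3 poisoned with Pb(OAc)2, quinoline, EtOAc, rt, stopped after 1 equiv H2
Reagents that add atoms: none
Why: Lindlar semihydrogenation of the terminal alkyne should stop at the vinyl group on the poisoned catalyst, leaving the trisubstituted prenyl alkene, the tertiary allylic C–O bond and the benzylic amine untouched.

Step 6
Reactants: 9 1-[3-[(dimethylamino)methyl]-2,6-dihydroxy-4-(2-methylbut-3-en-2-yloxy)-5-(3-methylbut-2-enyl)phenyl]-3-methylbutan-1-one
Product: 10 1-[2,4-dihydroxy-3-(3-methylbutanoyl)-6-(2-methylbut-3-en-2-yloxy)-5-(3-methylbut-2-enyl)phenyl]-N,N,N-trimethylmethanaminium iodide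
Conditions: MeI (3 equiv), Et2O, rt, dark; salt collected by filtration
Reagents that add atoms: iodomethane, CI
Why: Menshutkin N-alkylation; with no base present the tertiary amine is far more nucleophilic than the hydrogen-bonded phenols, and precipitation of the salt from ether removes it from further reaction.

Step 7
Reactants: 11 (2-ethoxy-2-oxoethyl)dimethylsulfonium bromide
Product: 12 ethyl 2-(dimethyl-lambda4-sulfanylidene)acetate
Conditions: 12.5 M aq NaOH (1.0 equiv), saturated aq K2CO3, CHCl3, 5–10 °C; dried over K2CO3, concentrated cold, used at once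
Reagents that add atoms: none
Why: deprotonation of the CH2 group flanked by sulfonium and ester gives the isolable ester-stabilised sulfonium ylide.

Step 8
Reactants: 10 1-[2,4-dihydroxy-3-(3-methylbutanoyl)-6-(2-methylbut-3-en-2-yloxy)-5-(3-methylbut-2-enyl)phenyl]-N,N,N-trimethylmethanaminium iodide; 12 ethyl 2-(dimethyl-lambda4-sulfanylidene)acetate
Product: 15 ethyl (2R)-6-hydroxy-4-(2-methylbut-3-en-2-yloxy)-7-(3-methylbutanoyl)-5-(3-methylbut-2-enyl)-2,3-dihydro-1-benzofuran-2-carboxylate, via ortho-quinone methide 13 (not isolated), via sulfonium phenoxide betaine 14 (not isolated)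
Conditions: 12 (2 equiv), Cs2CO3 (powdered, 2.2 equiv), 3-[3,5-bis(trifluoromethyl)anilino]-4-[(9-deoxy-epi-quinin-9-yl or 9-deoxy-epi-quinidin-9-yl)amino]cyclobut-3-ene-1,2-dione (10 mol%, pseudo-enantiomer giving the 2R configuration), CHCl3/PhMe, −20 °C
Reagents that add atoms: none
Why: Proposed new method: carbonate deprotonates the hydroxyl ortho to the ammoniomethyl group of 10 and 1,4-elimination of NMe3 releases the ortho-quinone methide 13, whose carbonyl can only be the oxygen next to the acyl-bearing carbon because the other flanking oxygen is an ether; the nucleophilic carbon of ylide 12 then adds to the exocyclic CH2 (bond C3–C2), rearomatising ring A to the phenoxide–sulfonium betaine 14. The phenoxide displaces dimethyl sulfide at the sulfonium carbon in a 5-exo-tet SN2 closure with inversion (bond O1–C2), which forms ring B. The closest known reaction type is the organocatalytic asymmetric [4+1] annulation of in situ ortho-quinone methides with stabilised sulfur ylides to 2,3-dihydrobenzofurans, in which the methide carbon carries a substituent and becomes a stereocentre in the conjugate addition; here the methide carbon is CH2, so C2 is the only stereocentre and has to be set in the ring closure. Because C2–H of 14 lies between a sulfonium and an ester it is acidic and the two epimers interconvert (through the ylide form and by retro-addition), so the closure can run as a dynamic kinetic resolution in which the squaramide, hydrogen-bonded to the phenoxide oxygen and the ester carbonyl and assisted by its ammonium arm, selects the (S)-betaine, which closes with inversion to (2R)-15. The step needs the right fusion sense (secured by the C4 ether), attack of the stabilised ylide on the methide and not on the chelated aryl ketone, and O-alkylation ahead of elimination to a cinnamate (favoured by the intramolecular 5-exo geometry); slow heterogeneous release of 13 keeps its concentration low, which should suppress its dimerisation and the uncatalysed closure.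

Step 9
Reactants: 15 ethyl (2R)-6-hydroxy-4-(2-methylbut-3-en-2-yloxy)-7-(3-methylbutanoyl)-5-(3-methylbut-2-enyl)-2,3-dihydro-1-benzofuran-2-carboxylate
Product: 17 1-[(2R)-6-hydroxy-2-(2-hydroxypropan-2-yl)-4-(2-methylbut-3-en-2-yloxy)-5-(3-methylbut-2-enyl)-2,3-dihydro-1-benzofuran-7-yl]-3-methylbutan-1-one, via methyl ketone 16 (not isolated)
Conditions: MeMgBr (5 equiv), THF, −40 to 0 °C (ester added to the Grignard reagent); aq NH4Cl
Reagents that add atoms: methylmagnesium bromide, C[Mg]Br
Why: Grignard double addition to the ester through methyl ketone 16; the first equivalent turns the C6 phenol into a magnesium phenoxide chelated to the C7 ketone (a vinylogous carboxylate flanked by two ortho substituents), so the ester activated by its α-oxygen should be attacked selectively, and at low temperature addition outruns deprotonation at C2, which keeps its configuration.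

Step 10
Reactants: 17 1-[(2R)-6-hydroxy-2-(2-hydroxypropan-2-yl)-4-(2-methylbut-3-en-2-yloxy)-5-(3-methylbut-2-enyl)-2,3-dihydro-1-benzofuran-7-yl]-3-methylbutan-1-one
Product: 18 (2R)-6-hydroxy-2-(2-hydroxypropan-2-yl)-7-(3-methylbutanoyl)-5,5-bis(3-methylbut-2-enyl)-2,3-dihydro-1-benzofuran-4(5H)-one
Conditions: PhMe (degassed), 110 °C, sealed tube
Reagents that add atoms: none
Why: aromatic Claisen rearrangement ([3,3]-sigmatropic shift) of an aryl 1,1-dimethylallyl ether with both ortho carbons substituted: the allyl terminus should bond to C5 rather than C3a because the chelated ortho-hydroxy ketone (C6–OH to the C7 acyl) fixes double-bond character in C4–C5 and attack at C3a would create a quaternary ring-fusion carbon, the C5 dienone cannot rearomatise and is held as the hydrogen-bonded enol of a cyclic β-triketone (a C3a dienone can revert by retro-Claisen and drain to it), and C2 is remote and untouched.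

**Compound list**

1 | phloroglucinol (benzene-1,3,5-triol) | Oc1cc(O)cc(O)c1 | starting material
2 | isovaleryl chloride (3-methylbutanoyl chloride) | CC(C)CC(Cl)=O | starting material
3 | 3-methyl-1-(2,4,6-trihydroxyphenyl)butan-1-one | CC(C)CC(=O)c1c(O)cc(O)cc1O | intermediate
4 | prenyl bromide (1-bromo-3-methylbut-2-ene) | CC(C)=CCBr | starting material
5 | 3-methyl-1-[2,4,6-trihydroxy-3-(3-methylbut-2-enyl)phenyl]butan-1-one | CC(C)=CCc1c(O)cc(O)c(C(=O)CC(C)C)c1O | intermediate
6 | 3-chloro-3-methylbut-1-yne | CC(C)(Cl)C#C | starting material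
7 | 1-[2,6-dihydroxy-4-(2-methylbut-3-yn-2-yloxy)-3-(3-methylbut-2-enyl)phenyl]-3-methylbutan-1-one | CC(C)=CCc1c(OC(C)(C)C#C)cc(O)c(C(=O)CC(C)C)c1O | intermediate
8 | 1-[3-[(dimethylamino)methyl]-2,6-dihydroxy-4-(2-methylbut-3-yn-2-yloxy)-5-(3-methylbut-2-enyl)phenyl]-3-methylbutan-1-one | CC(C)=CCc1c(OC(C)(C)C#C)c(CN(C)C)c(O)c(C(=O)CC(C)C)c1O | intermediate
9 | 1-[3-[(dimethylamino)methyl]-2,6-dihydroxy-4-(2-methylbut-3-en-2-yloxy)-5-(3-methylbut-2-enyl)phenyl]-3-methylbutan-1-one | CC(C)=CCc1c(OC(C)(C)C=C)c(CN(C)C)c(O)c(C(=O)CC(C)C)c1O | intermediate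
10 | 1-[2,4-dihydroxy-3-(3-methylbutanoyl)-6-(2-methylbut-3-en-2-yloxy)-5-(3-methylbut-2-enyl)phenyl]-N,N,N-trimethylmethanaminium iodide | CC(C)=CCc1c(OC(C)(C)C=C)c(C[N+](C)(C)C)c(O)c(C(=O)CC(C)C)c1O.[I-] | intermediate
11 | (2-ethoxy-2-oxoethyl)dimethylsulfonium bromide | CCOC(=O)C[S+](C)C.[Br-] | starting material
12 | ethyl 2-(dimethyl-lambda4-sulfanylidene)acetate | CCOC(=O)C=S(C)C | intermediate
13 | ortho-quinone methide, formed in the flask: 3-hydroxy-6-methylidene-2-(3-methylbutanoyl)-5-(2-methylbut-3-en-2-yloxy)-4-(3-methylbut-2-enyl)cyclohexa-2,4-dien-1-one | CC(C)=CCC1=C(OC(C)(C)C=C)C(=C)C(=O)C(C(=O)CC(C)C)=C1O | intermediate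
14 | sulfonium phenoxide betaine, formed in the flask, both epimers at the sulfonium carbon interconverting: 2-[2-(dimethylsulfonio)-3-ethoxy-3-oxopropyl]-5-hydroxy-6-(3-methylbutanoyl)-3-(2-methylbut-3-en-2-yloxy)-4-(3-methylbut-2-enyl)phenolate | CC(C)=CCc1c(OC(C)(C)C=C)c(CC(C(=O)OCC)[S+](C)C)c([O-])c(C(=O)CC(C)C)c1O | intermediate
15 | ethyl (2R)-6-hydroxy-4-(2-methylbut-3-en-2-yloxy)-7-(3-methylbutanoyl)-5-(3-methylbut-2-enyl)-2,3-dihydro-1-benzofuran-2-carboxylate | CC(C)=CCc1c(OC(C)(C)C=C)c2c(O[C@@H](C(=O)OCC)C2)c(C(=O)CC(C)C)c1O | intermediate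
16 | methyl ketone, formed in the flask: 1-[(2R)-2-acetyl-6-hydroxy-4-(2-methylbut-3-en-2-yloxy)-5-(3-methylbut-2-enyl)-2,3-dihydro-1-benzofuran-7-yl]-3-methylbutan-1-one | CC(C)=CCc1c(OC(C)(C)C=C)c2c(O[C@@H](C(C)=O)C2)c(C(=O)CC(C)C)c1O | intermediate
17 | 1-[(2R)-6-hydroxy-2-(2-hydroxypropan-2-yl)-4-(2-methylbut-3-en-2-yloxy)-5-(3-methylbut-2-enyl)-2,3-dihydro-1-benzofuran-7-yl]-3-methylbutan-1-one | CC(C)=CCc1c(OC(C)(C)C=C)c2c(O[C@@H](C(C)(C)O)C2)c(C(=O)CC(C)C)c1O | intermediate
18 | (2R)-6-hydroxy-2-(2-hydroxypropan-2-yl)-7-(3-methylbutanoyl)-5,5-bis(3-methylbut-2-enyl)-2,3-dihydro-1-benzofuran-4(5H)-one (CNP0104249.1) | CC(C)=CCC1(CC=C(C)C)C(=O)C2=C(O[C@@H](C(C)(C)O)C2)C(C(=O)CC(C)C)=C1O | target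

**Step count and risks**

Total step count: 10. Longest linear sequence: 9 steps (steps 1–6 and 8–10 from phloroglucinol 1); step 7 is a one-step side branch.

Steps most likely to fail:

1. Step 8 (proposed new method). The two diastereomeric ring closures of the epimerising betaine may not be differentiated well enough by the hydrogen-bonding catalyst, or the uncatalysed closure may compete, so that the ester forms with low enantiomeric purity; the quinone methide may also dimerise before it is trapped. Fallback: setting out from 10 and 12, the annulation is run with Cs2CO3 alone in CH2Cl2 at 0 °C, which is the known racemic [4+1] reaction of ortho-quinone methides with ester-stabilised sulfonium ylides and should give racemic ethyl 6-hydroxy-4-(2-methylbut-3-en-2-yloxy)-7-(3-methylbutanoyl)-5-(3-methylbut-2-enyl)-2,3-dihydro-1-benzofuran-2-carboxylate F1. Preparative chromatography on an amylose tris(3,5-dimethylphenylcarbamate) stationary phase then separates the (2R)-ester, at which the route is rejoined as compound 15, from ethyl (2S)-6-hydroxy-4-(2-methylbut-3-en-2-yloxy)-7-(3-methylbutanoyl)-5-(3-methylbut-2-enyl)-2,3-dihydro-1-benzofuran-2-carboxylate F2. F2 can be epimerised at C2 with DBU back to F1 and resubmitted.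

2. Step 10. The allyl group may migrate to the other ortho carbon (C3a), or the tertiary allyl ether may fragment with loss of isoprene on heating, instead of shifting to C5. Fallback: setting out from 17, the zerovalent palladium complex Pd(PPh3)4 (5 mol%) with morpholine in THF at rt cleaves the tertiary allyl aryl ether through a π-allyl complex and should give 1-[(2R)-4,6-dihydroxy-2-(2-hydroxypropan-2-yl)-5-(3-methylbut-2-enyl)-2,3-dihydro-1-benzofuran-7-yl]-3-methylbutan-1-one F3. Alkylative dearomatisation of its dianion with prenyl bromide 4 (NaOMe, MeOH, 0 °C), the known C-prenylation of acylphloroglucinols at the ring carbon between two oxygenated carbons, then returns to the route at target 18.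

3. Step 9. The Grignard reagent may add to the aryl ketone in competition with the ester, or may deprotonate C2 and erode its configuration. Fallback: setting out from 15, the order of the last two operations is reversed. Heating 15 in toluene at 110 °C should effect the Claisen shift first and give ethyl (2R)-6-hydroxy-7-(3-methylbutanoyl)-5,5-bis(3-methylbut-2-enyl)-4-oxo-3,5-dihydro-2H-1-benzofuran-2-carboxylate F4. MeMgBr (5 equiv, THF, −40 to 0 °C) first deprotonates this β-triketone enol to a delocalised magnesium enolate in which all ring-bound carbonyl carbons are deactivated, so that only the ester is left to take up two methyl groups; this returns to the route at target 18.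

**Further compounds**

F1 | step 8 | racemic ethyl 6-hydroxy-4-(2-methylbut-3-en-2-yloxy)-7-(3-methylbutanoyl)-5-(3-methylbut-2-enyl)-2,3-dihydro-1-benzofuran-2-carboxylate | CC(C)=CCc1c(OC(C)(C)C=C)c2c(OC(C(=O)OCC)C2)c(C(=O)CC(C)C)c1O
F2 | step 8 | ethyl (2S)-6-hydroxy-4-(2-methylbut-3-en-2-yloxy)-7-(3-methylbutanoyl)-5-(3-methylbut-2-enyl)-2,3-dihydro-1-benzofuran-2-carboxylate | CC(C)=CCc1c(OC(C)(C)C=C)c2c(O[C@H](C(=O)OCC)C2)c(C(=O)CC(C)C)c1O
F3 | step 10 | 1-[(2R)-4,6-dihydroxy-2-(2-hydroxypropan-2-yl)-5-(3-methylbut-2-enyl)-2,3-dihydro-1-benzofuran-7-yl]-3-methylbutan-1-one | CC(C)=CCc1c(O)c2c(O[C@@H](C(C)(C)O)C2)c(C(=O)CC(C)C)c1O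
F4 | step 9 | ethyl (2R)-6-hydroxy-7-(3-methylbutanoyl)-5,5-bis(3-methylbut-2-enyl)-4-oxo-3,5-dihydro-2H-1-benzofuran-2-carboxylate | CC(C)=CCC1(CC=C(C)C)C(=O)C2=C(O[C@@H](C(=O)OCC)C2)C(C(=O)CC(C)C)=C1O
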